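**Retrosynthetic overview**
- Endgame: fluoride desilylation ⇐ Dess–Martin oxidation of the C5′ carbinol ⇐ C12′–C13′ enone from a Weinreb amide and an (E)-alkenyllithium.
- C4′–C5′: α-selective, geometry-retaining allylbarium addition of an aryl-substituted (E)-allyl chloride (fragment A) to a (Z)-enal (fragment B).
- Fragment B: C7′–C8′ by B-alkyl Suzuki coupling of (Z)-3-iodobut-2-en-1-ol with the 9-BBN adduct of an (R)-2-methylpent-4-enoyl Weinreb amide; C11′ by Evans allylation.
- Fragment A: Ar–C1′ and the 2′E alkene by copper-catalysed SN2′ opening of isoprene monoxide with an aryl Grignard reagent; the phenol oxygen by iridium-catalysed C–H borylation/oxidation.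
- No ring is formed in the route; the only ring, the benzene ring, is bought as 1-bromo-2-methoxy-3-methylbenzene.

Assumption: the target is the (2′E,6′Z,11′R,13′E) isomer exactly as the SMILES encodes it, and the starting materials named below are taken as catalogue compounds.

**Fragment A**

Step 1
Reactants: 1 1-bromo-2-methoxy-3-methylbenzene
Product: 3 3-bromo-4-methoxy-5-methylphenol, via aryl pinacol boronate 2 (not isolated)
Conditions: [Ir(OMe)(cod)]2 (1.5 mol%), dtbpy (3 mol%), HBpin (1.5 equiv), THF, 80 °C; then KHSO5 (as the triple salt 2KHSO5·KHSO4·K2SO4), acetone/H2O, rt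
Reagents that add atoms: pinacolborane, CC1(C)OBOC1(C)C (boron and pinacol held only in 2); potassium peroxymonosulfate KHSO5, [K+].[O-]S(=O)(=O)OO (the phenol oxygen)
Why: Sterically governed iridium-catalysed C–H borylation takes the only ring C–H with no ortho neighbour (para to OMe), and oxidation of the C–B bond gives the phenol with the C–Br bond untouched.

Step 2
Reactants: 3 3-bromo-4-methoxy-5-methylphenol
Product: 4 (3-bromo-4-methoxy-5-methylphenoxy)(tert-butyl)dimethylsilane
Conditions: TBSCl, imidazole, DMF, rt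
Reagents that add atoms: tert-butyldimethylsilyl chloride (TBSCl), CC(C)(C)[Si](C)(C)Cl
Why: Standard phenol silylation gives an aryl TBS ether that survives the organometallic steps and is removed by fluoride at the end.

Step 3
Reactants: 4 (3-bromo-4-methoxy-5-methylphenoxy)(tert-butyl)dimethylsilane; 5 2-methyl-2-vinyloxirane (isoprene monoxide, racemic)
Product: 7 (E)-4-[5-(tert-butyldimethylsilyloxy)-2-methoxy-3-methylphenyl]-2-methylbut-2-en-1-ol, via arylmagnesium bromide 6 (not isolated)
Conditions: Mg, THF, 50 °C; then CuBr·SMe2 (10 mol%), 5, THF, −30 → 0 °C; aq NH4Cl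
Reagents that add atoms: magnesium, [Mg] (held only in 6)
Why: Copper-catalysed SN2′ opening of the vinyl oxirane by the aryl Grignard reagent puts the aryl group on the vinyl terminus and gives the trisubstituted allylic alcohol mainly as the E isomer (about 9:1, minor Z isomer removed by chromatography).

Step 4
Reactants: 7 (E)-4-[5-(tert-butyldimethylsilyloxy)-2-methoxy-3-methylphenyl]-2-methylbut-2-en-1-ol
Product: 9 (E)-tert-butyl[3-(4-chloro-3-methylbut-2-en-1-yl)-4-methoxy-5-methylphenoxy]dimethylsilane, via allylic mesylate 8 (not isolated)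
Conditions: MsCl, LiCl, 2,4,6-collidine, DMF, 0 °C
Reagents that add atoms: methanesulfonyl chloride, CS(=O)(=O)Cl (held only in 8); lithium chloride, [Li+].[Cl-] (the chlorine of 9)
Why: Collington–Meyers chlorination displaces the primary allylic mesylate by chloride in an SN2 step without allylic transposition or loss of E geometry.

**Fragment B**

Step 5
Reactants: 10 (S)-4-benzyl-3-propanoyl-1,3-oxazolidin-2-one; 11 allyl iodide
Product: 13 (S)-4-benzyl-3-[(R)-2-methylpent-4-enoyl]-1,3-oxazolidin-2-one, via sodium Z-enolate 12 (not isolated)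
Conditions: NaN(SiMe3)2, THF, −78 °C; then 11, −78 → −45 °C
Reagents that add atoms: sodium bis(trimethylsilyl)amide, [Na+].C[Si](C)(C)[N-][Si](C)(C)C (sodium held only in 12)
Why: Evans asymmetric alkylation: the chelated Z-enolate is allylated on the face opposite the benzyl group, which sets the α-carbon (the later C11′) as R with about 98:2 dr.

Step 6
Reactants: 13 (S)-4-benzyl-3-[(R)-2-methylpent-4-enoyl]-1,3-oxazolidin-2-one
Product: 14 (R)-N-methoxy-N,2-dimethylpent-4-enamide
Conditions: MeNH(OMe)·HCl, AlMe3, CH2Cl2, 0 °C → rt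
Reagents that add atoms: N,O-dimethylhydroxylamine hydrochloride, CNOC.Cl
Why: Aluminium amide transamination (Weinreb amide formation) cleaves the exocyclic imide carbonyl without epimerising the α-centre and releases the auxiliary.

Step 7
Reactants: 15 but-2-yn-1-ol
Product: 17 (Z)-3-iodobut-2-en-1-ol, via cyclic sodium alkenylalanate 16 (not isolated)
Conditions: NaAlH2(OCH2CH2OMe)2, Et2O, 0 °C → rt; then I2, THF, −78 → 0 °C
Reagents that add atoms: sodium bis(2-methoxyethoxy)aluminium dihydride, [Na+].COCCO[AlH2-]OCCOC (held only in 16); iodine, II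
Why: Hydroxyl-directed trans-hydroalumination places aluminium on C3 in a five-membered alanate, and iodinolysis with retention gives only the Z iodoalkene.

Step 8
Reactants: 14 (R)-N-methoxy-N,2-dimethylpent-4-enamide; 17 (Z)-3-iodobut-2-en-1-ol
Product: 19 (R,Z)-8-hydroxy-N-methoxy-N,2,6-trimethyloct-6-enamide, via B-alkyl-9-BBN borane 18 (not isolated)
Conditions: 9-BBN (1.1 equiv), THF, 0 °C → rt; then 17, PdCl2(dppf) (5 mol%), AsPh3, Cs2CO3, DMF/THF/H2O, rt
Reagents that add atoms: 9-borabicyclo[3.3.1]nonane, B1C2CCCC1CCC2 (held only in 18)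
Why: Anti-Markovnikov hydroboration of the terminal alkene followed by B-alkyl Suzuki–Miyaura coupling, which retains the geometry of the alkenyl iodide, so the new chain is cis to CH2OH (Z).

Step 9
Reactants: 19 (R,Z)-8-hydroxy-N-methoxy-N,2,6-trimethyloct-6-enamide
Product: 20 (R,Z)-N-methoxy-N,2,6-trimethyl-8-oxooct-6-enamide
Conditions: TEMPO (10 mol%), PhI(OAc)2, CH2Cl2, 0 °C → rt
Reagents that add atoms: none
Why: Oxoammonium (TEMPO/PhI(OAc)2) oxidation of the allylic alcohol stops at the aldehyde and does not isomerise Z-enals (the nerol-to-neral case).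

**Alkenyl iodide**

Step 10
Reactants: 21 trimethyl[(2-methylbut-3-yn-2-yl)oxy]silane
Product: 23 (E)-[(4-iodo-2-methylbut-3-en-2-yl)oxy]trimethylsilane, via E-alkenylzirconocene chloride 22 (not isolated)
Conditions: Cp2Zr(H)Cl, THF, rt; then I2, 0 °C
Reagents that add atoms: zirconocene chloride hydride Cp2Zr(H)Cl, [H][Zr](Cl)(C1C=CC=C1)C1C=CC=C1 (held only in 22); iodine, II
Why: Schwartz hydrozirconation adds Zr–H syn with zirconium on the terminal carbon, and iodinolysis with retention gives the E alkenyl iodide.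

**Coupling and endgame**

Step 11
Reactants: 9 (E)-tert-butyl[3-(4-chloro-3-methylbut-2-en-1-yl)-4-methoxy-5-methylphenoxy]dimethylsilane; 20 (R,Z)-N-methoxy-N,2,6-trimethyl-8-oxooct-6-enamide
Product: 25 (2R,6Z,10E)-12-[5-(tert-butyldimethylsilyloxy)-2-methoxy-3-methylphenyl]-8-hydroxy-N-methoxy-N,2,6,10-tetramethyldodeca-6,10-dienamide (both C8 epimers), via allylbarium chloride 24 (not isolated)
Conditions: BaI2, lithium biphenylide LiC12H10 (2 equiv), THF, rt; 9 (slight excess over barium), −78 °C; then 20, −78 °C, 30 min; aq NH4Cl at −78 °C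
Reagents that add atoms: barium diiodide, [Ba+2].[I-].[I-] (barium held only in 24)
Why: Yamamoto allylbarium addition: the allylbarium formed at −78 °C keeps its E geometry and attacks the aldehyde through its α-carbon (1,2-addition) faster than it touches the Weinreb amide, and the uncontrolled carbinol centre is erased by oxidation in step 13.

Step 12
Reactants: 25 (2R,6Z,10E)-12-[5-(tert-butyldimethylsilyloxy)-2-methoxy-3-methylphenyl]-8-hydroxy-N-methoxy-N,2,6,10-tetramethyldodeca-6,10-dienamide; 23 (E)-[(4-iodo-2-methylbut-3-en-2-yl)oxy]trimethylsilane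
Product: 28 (3E,6R,10Z,14E)-16-[5-(tert-butyldimethylsilyloxy)-2-methoxy-3-methylphenyl]-12-hydroxy-2,6,10,14-tetramethyl-2-(trimethylsilyloxy)hexadeca-3,10,14-trien-5-one, via E-alkenyllithium 26 (not isolated), via dilithio tetrahedral adduct 27 (not isolated)
Conditions: 23 (3.3 equiv), t-BuLi (2 equiv per 23), Et2O, −78 °C; then 25, THF, −78 → −40 °C; inverse quench into cold aq NH4Cl
Reagents that add atoms: tert-butyllithium, [Li]C(C)(C)C (lithium held only in 26 and 27)
Why: Lithium–iodine exchange with retention gives the E alkenyllithium, one equivalent of which deprotonates the hydroxyl while a second adds to the Weinreb amide to give a chelated tetrahedral adduct that collapses to the E-enone only on work-up, so there is no over-addition and no epimerisation (Weinreb ketone synthesis).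

Step 13
Reactants: 28 (3E,6R,10Z,14E)-16-[5-(tert-butyldimethylsilyloxy)-2-methoxy-3-methylphenyl]-12-hydroxy-2,6,10,14-tetramethyl-2-(trimethylsilyloxy)hexadeca-3,10,14-trien-5-one
Product: 29 (3E,6R,10Z,14E)-16-[5-(tert-butyldimethylsilyloxy)-2-methoxy-3-methylphenyl]-2,6,10,14-tetramethyl-2-(trimethylsilyloxy)hexadeca-3,10,14-triene-5,12-dione
Conditions: Dess–Martin periodinane, NaHCO3, CH2Cl2, 0 °C; fast chromatography on deactivated silica
Reagents that add atoms: none
Why: Buffered Dess–Martin oxidation turns the allylic/homoallylic carbinol into the ketone under neutral conditions that leave the skipped (β,γ) E-alkene, the Z-enone and the α-methyl centre unchanged.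

Step 14
Reactants: 29 (3E,6R,10Z,14E)-16-[5-(tert-butyldimethylsilyloxy)-2-methoxy-3-methylphenyl]-2,6,10,14-tetramethyl-2-(trimethylsilyloxy)hexadeca-3,10,14-triene-5,12-dione
Product: 30 (3E,6R,10Z,14E)-2-hydroxy-16-(5-hydroxy-2-methoxy-3-methylphenyl)-2,6,10,14-tetramethylhexadeca-3,10,14-triene-5,12-dione (the target; 2′E,6′Z,11′R,13′E in side-chain numbering)
Conditions: Bu4NF, AcOH (1:1), THF, 0 °C
Reagents that add atoms: none
Why: Acetic acid-buffered fluoride desilylation cleaves the aryl TBS ether and the tertiary TMS ether without leaving free phenoxide or alkoxide base that could isomerise the skipped dienone or epimerise C11′.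

**Compound list**

1 | 1-bromo-2-methoxy-3-methylbenzene | COc1c(C)cccc1Br | starting material
2 | 2-(3-bromo-4-methoxy-5-methylphenyl)-4,4,5,5-tetramethyl-1,3,2-dioxaborolane | COc1c(C)cc(cc1Br)B1OC(C)(C)C(C)(C)O1 | intermediate (not isolated)
3 | 3-bromo-4-methoxy-5-methylphenol | COc1c(C)cc(O)cc1Br | intermediate
4 | (3-bromo-4-methoxy-5-methylphenoxy)(tert-butyl)dimethylsilane | COc1c(C)cc(O[Si](C)(C)C(C)(C)C)cc1Br | intermediate
5 | 2-methyl-2-vinyloxirane (racemic) | CC1(CO1)C=C | starting material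
6 | [5-(tert-butyldimethylsilyloxy)-2-methoxy-3-methylphenyl]magnesium bromide | COc1c(C)cc(O[Si](C)(C)C(C)(C)C)cc1[Mg]Br | intermediate (not isolated)
7 | (E)-4-[5-(tert-butyldimethylsilyloxy)-2-methoxy-3-methylphenyl]-2-methylbut-2-en-1-ol | COc1c(C)cc(O[Si](C)(C)C(C)(C)C)cc1C/C=C(\C)CO | intermediate
8 | (E)-4-[5-(tert-butyldimethylsilyloxy)-2-methoxy-3-methylphenyl]-2-methylbut-2-en-1-yl methanesulfonate | COc1c(C)cc(O[Si](C)(C)C(C)(C)C)cc1C/C=C(\C)COS(C)(=O)=O | intermediate (not isolated)
9 | (E)-tert-butyl[3-(4-chloro-3-methylbut-2-en-1-yl)-4-methoxy-5-methylphenoxy]dimethylsilane | COc1c(C)cc(O[Si](C)(C)C(C)(C)C)cc1C/C=C(\C)CCl | intermediate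
10 | (S)-4-benzyl-3-propanoyl-1,3-oxazolidin-2-one | CCC(=O)N1[C@@H](Cc2ccccc2)COC1=O | starting material
11 | allyl iodide (3-iodoprop-1-ene) | C=CCI | starting material
12 | sodium (Z)-enolate of 10 | C/C=C(\[O-])N1[C@@H](Cc2ccccc2)COC1=O.[Na+] | intermediate (not isolated)
13 | (S)-4-benzyl-3-[(R)-2-methylpent-4-enoyl]-1,3-oxazolidin-2-one | C=CC[C@@H](C)C(=O)N1[C@@H](Cc2ccccc2)COC1=O | intermediate
14 | (R)-N-methoxy-N,2-dimethylpent-4-enamide | C=CC[C@@H](C)C(=O)N(C)OC | intermediate
15 | but-2-yn-1-ol | CC#CCO | starting material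
16 | sodium 2,2-bis(2-methoxyethoxy)-3-methyl-2,5-dihydro-1,2-oxaaluminol-2-uide | CC1=CCO[Al-]1(OCCOC)OCCOC.[Na+] | intermediate (not isolated)
17 | (Z)-3-iodobut-2-en-1-ol | C/C(I)=C/CO | intermediate
18 | (R)-5-(9-borabicyclo[3.3.1]nonan-9-yl)-N-methoxy-N,2-dimethylpentanamide | B1(CCC[C@@H](C)C(=O)N(C)OC)C2CCCC1CCC2 | intermediate (not isolated)
19 | (R,Z)-8-hydroxy-N-methoxy-N,2,6-trimethyloct-6-enamide | OC/C=C(/C)CCC[C@@H](C)C(=O)N(C)OC | intermediate
20 | (R,Z)-N-methoxy-N,2,6-trimethyl-8-oxooct-6-enamide | O=C/C=C(/C)CCC[C@@H](C)C(=O)N(C)OC | intermediate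
21 | trimethyl[(2-methylbut-3-yn-2-yl)oxy]silane | C#CC(C)(C)O[Si](C)(C)C | starting material
22 | (E)-chlorobis(cyclopentadienyl)[3-methyl-3-(trimethylsilyloxy)but-1-en-1-yl]zirconium | C[Si](C)(C)OC(C)(C)/C=C/[Zr](Cl)(C1C=CC=C1)C1C=CC=C1 | intermediate (not isolated)
23 | (E)-[(4-iodo-2-methylbut-3-en-2-yl)oxy]trimethylsilane | C[Si](C)(C)OC(C)(C)/C=C/I | intermediate
24 | (E)-{4-[5-(tert-butyldimethylsilyloxy)-2-methoxy-3-methylphenyl]-2-methylbut-2-en-1-yl}barium chloride | COc1c(C)cc(O[Si](C)(C)C(C)(C)C)cc1C/C=C(\C)C[Ba]Cl | intermediate (not isolated)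
25 | (2R,6Z,10E)-12-[5-(tert-butyldimethylsilyloxy)-2-methoxy-3-methylphenyl]-8-hydroxy-N-methoxy-N,2,6,10-tetramethyldodeca-6,10-dienamide (C8 epimers) | COc1c(C)cc(O[Si](C)(C)C(C)(C)C)cc1C/C=C(\C)CC(O)/C=C(/C)CCC[C@@H](C)C(=O)N(C)OC | intermediate
26 | (E)-[3-methyl-3-(trimethylsilyloxy)but-1-en-1-yl]lithium | C[Si](C)(C)OC(C)(C)/C=C/[Li] | intermediate (not isolated)
27 | dilithium salt of the tetrahedral N-methoxy-N-methyl hemiaminal adduct of 25 and 26 | COc1c(C)cc(O[Si](C)(C)C(C)(C)C)cc1C/C=C(\C)CC(O[Li])/C=C(/C)CCC[C@@H](C)C(O[Li])(N(C)OC)/C=C/C(C)(C)O[Si](C)(C)C | intermediate (not isolated)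
28 | (3E,6R,10Z,14E)-16-[5-(tert-butyldimethylsilyloxy)-2-methoxy-3-methylphenyl]-12-hydroxy-2,6,10,14-tetramethyl-2-(trimethylsilyloxy)hexadeca-3,10,14-trien-5-one | COc1c(C)cc(O[Si](C)(C)C(C)(C)C)cc1C/C=C(\C)CC(O)/C=C(/C)CCC[C@@H](C)C(=O)/C=C/C(C)(C)O[Si](C)(C)C | intermediate
29 | (3E,6R,10Z,14E)-16-[5-(tert-butyldimethylsilyloxy)-2-methoxy-3-methylphenyl]-2,6,10,14-tetramethyl-2-(trimethylsilyloxy)hexadeca-3,10,14-triene-5,12-dione | COc1c(C)cc(O[Si](C)(C)C(C)(C)C)cc1C/C=C(\C)CC(=O)/C=C(/C)CCC[C@@H](C)C(=O)/C=C/C(C)(C)O[Si](C)(C)C | intermediate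
30 | (3E,6R,10Z,14E)-2-hydroxy-16-(5-hydroxy-2-methoxy-3-methylphenyl)-2,6,10,14-tetramethylhexadeca-3,10,14-triene-5,12-dione | COc1c(C)cc(O)cc1C/C=C(\C)CC(=O)/C=C(/C)CCC[C@@H](C)C(=O)/C=C/C(C)(C)O | target

**Step count**
Total steps: 14 (fragment A: 4; fragment B: 5; alkenyl iodide: 1; coupling and endgame: 4).
Longest linear sequence: 8 steps (steps 1–4 then 11–14; equally steps 5, 6, 8, 9 then 11–14).

**Three steps most likely to fail, each with a fallback**

Step 11 (allylbarium coupling). It needs freshly made activated barium, the α/γ ratio has to hold for this aryl-bearing allyl chloride, and surplus allylbarium or surplus reductant can attack the Weinreb amide. The fallback sets out from 20 and from 6 (the Grignard reagent of step 3) and comes back to the route at 25. Barbier propargylation of 20 (propargyl bromide, Zn, THF/aq NH4Cl, 0 °C) gives the homopropargylic alcohol F1. Separately, 6 is trapped with paraformaldehyde (THF, 0 °C → rt) to give the benzyl alcohol F2, which SOCl2 (CH2Cl2, 0 °C) converts into the benzyl chloride F3. Zirconium-catalysed syn-methylalumination of F1 (AlMe3, 3 equiv, Cp2ZrCl2, 20 mol%, CH2Cl2, rt) gives the E-alkenylalane F4, which is coupled in the same flask with F3 under Pd(PPh3)4 (5 mol%, THF, rt) with retention to give 25. Here the 2′E alkene is built on the alkyne, so no allylmetal and no α/γ question arises.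

Step 12 (alkenyllithium addition). It uses excess t-BuLi-derived reagent on a substrate with a free hydroxyl, and the TMS ether of 23 may not hold through the exchange. The fallback sets out from 25 and comes back to the route at 30. CH2=CHMgBr (3 equiv, THF, −20 °C, cold aqueous citric acid quench) converts the Weinreb amide of 25 into the vinyl ketone F5. Cross-metathesis of F5 with 2-methylbut-3-en-2-ol (5 equiv) using the second-generation Hoveyda–Grubbs catalyst RuCl2(H2IMes)(=CH-C6H4-2-O-i-Pr) (5 mol%, CH2Cl2, 40 °C) gives the E hydroxy-enone F6; the trisubstituted alkenes do not take part. Dess–Martin periodinane/NaHCO3 oxidises F6 to the dione F7, and Bu4NF/AcOH removes the aryl TBS group to give 30.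

Step 3 (SN2′ opening of isoprene monoxide). The SN2′/SN2 ratio and the E/Z ratio may be lower than needed with this ortho-substituted aryl nucleophile. The fallback sets out from 6 and comes back to the route at 7. Coupling of 6 with 1-bromo-3-methylbut-2-ene (Li2CuCl4, 3 mol%, THF, 0 °C) gives the prenyl arene F8. Allylic oxidation of F8 with SeO2 (cat.) and t-BuOOH (CH2Cl2, rt) hydroxylates the E-methyl group selectively to give 7, together with some of the enal F9, which NaBH4 (MeOH, 0 °C) reduces to 7. Here the E geometry comes from the intrinsic selectivity of the selenium dioxide ene/[2,3] sequence instead of from the epoxide opening.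

**Further compounds**
F1 | step 11 | (2R,6Z)-8-hydroxy-N-methoxy-N,2,6-trimethylundec-6-en-10-ynamide | C#CCC(O)/C=C(/C)CCC[C@@H](C)C(=O)N(C)OC
F2 | step 11 | [5-(tert-butyldimethylsilyloxy)-2-methoxy-3-methylphenyl]methanol | COc1c(C)cc(O[Si](C)(C)C(C)(C)C)cc1CO
F3 | step 11 | tert-butyl[3-(chloromethyl)-4-methoxy-5-methylphenoxy]dimethylsilane | COc1c(C)cc(O[Si](C)(C)C(C)(C)C)cc1CCl
F4 | step 11 | (E)-alkenyldimethylalane from F1 (O-dimethylaluminium alkoxide) | C[Al](C)/C=C(\C)CC(O[Al](C)C)/C=C(/C)CCC[C@@H](C)C(=O)N(C)OC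
F5 | step 12 | (4R,8Z,12E)-14-[5-(tert-butyldimethylsilyloxy)-2-methoxy-3-methylphenyl]-10-hydroxy-4,8,12-trimethyltetradeca-1,8,12-trien-3-one | COc1c(C)cc(O[Si](C)(C)C(C)(C)C)cc1C/C=C(\C)CC(O)/C=C(/C)CCC[C@@H](C)C(=O)C=C
F6 | step 12 | (3E,6R,10Z,14E)-16-[5-(tert-butyldimethylsilyloxy)-2-methoxy-3-methylphenyl]-2,12-dihydroxy-2,6,10,14-tetramethylhexadeca-3,10,14-trien-5-one | COc1c(C)cc(O[Si](C)(C)C(C)(C)C)cc1C/C=C(\C)CC(O)/C=C(/C)CCC[C@@H](C)C(=O)/C=C/C(C)(C)O
F7 | step 12 | (3E,6R,10Z,14E)-16-[5-(tert-butyldimethylsilyloxy)-2-methoxy-3-methylphenyl]-2-hydroxy-2,6,10,14-tetramethylhexadeca-3,10,14-triene-5,12-dione | COc1c(C)cc(O[Si](C)(C)C(C)(C)C)cc1C/C=C(\C)CC(=O)/C=C(/C)CCC[C@@H](C)C(=O)/C=C/C(C)(C)O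
F8 | step 3 | tert-butyl[4-methoxy-3-methyl-5-(3-methylbut-2-en-1-yl)phenoxy]dimethylsilane | COc1c(C)cc(O[Si](C)(C)C(C)(C)C)cc1CC=C(C)C
F9 | step 3 | (E)-4-[5-(tert-butyldimethylsilyloxy)-2-methoxy-3-methylphenyl]-2-methylbut-2-enal | COc1c(C)cc(O[Si](C)(C)C(C)(C)C)cc1C/C=C(\C)C=O
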